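**Retrosynthetic overview**

1. Target ⇐ fully O-protected precursor (six methyl ethers, one 3,4-dimethoxybenzyl ether) by a single Lewis-acid deprotection; the E-styryl arm ⇐ Heck coupling of a 5-iodo-2,3-dihydrobenzofuran with 3,5-dimethoxystyrene.
2. Key disconnection C2–C3: the dihydrofuran ring ⇐ cobalt-porphyrin metalloradical cyclisation of a diaryldiazomethane (carbene radical, 1,5-hydrogen-atom transfer from the ortho ArCH2O group, radical ring closure); both stereocentres are set here.
3. Diazo compound ⇐ tosylhydrazone ⇐ diaryl ketone ⇐ three-component carbonylative Suzuki coupling (aryl iodide + CO + 3,5-dimethoxyphenylboronate).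
4. Aryl diiodide ⇐ resorcinol (di-iodination, then double O-benzylation with 3,4-dimethoxybenzyl chloride made from veratrole and formaldehyde; one benzyl group becomes C2 with its aryl ring, the other protects O6); boronate and styrene ⇐ 1,3-dimethoxybenzene by C–H borylation and vinylation.
5. Ring order: the four benzene rings are bought; the dihydrofuran ring is the only ring closed (step 8).

Assumption: 1,2-dimethoxybenzene and 1,3-dimethoxybenzene are used as the commercial O-methyl-protected forms of catechol and resorcinol; all methyl groups are protecting groups and come off in step 10.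

Stereochemistry check: the target SMILES corresponds to (2S,3S), which is the trans-2,3-diaryl arrangement; the same descriptors hold for 15 and 16.

**Route**

Step 1
Reactants: 1 1,2-dimethoxybenzene (veratrole); 2 formaldehyde (as paraformaldehyde)
Product: 3 4-(chloromethyl)-1,2-dimethoxybenzene (3,4-dimethoxybenzyl chloride)
Conditions: (CH2O)n (1 equiv), HCl (g), conc. aq. HCl, toluene, 0–10 °C; 1 in twofold excess
Reagents that add atoms: hydrogen chloride, Cl
Why: Blanc chloromethylation: the hydroxymethyl cation attacks veratrole para to a methoxy group and HCl turns the benzylic alcohol into the chloride, the excess of arene limiting diarylmethane and bis-chloromethyl by-products.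

Step 2
Reactants: 4 benzene-1,3-diol (resorcinol)
Product: 5 4,6-diiodobenzene-1,3-diol
Conditions: ICl (2.1 equiv), Et2O, 0 °C → rt; aq. Na2S2O3 wash
Reagents that add atoms: iodine monochloride, ICl
Why: Electrophilic aromatic iodination: ICl substitutes the two positions that are ortho to one hydroxyl and para to the other (C4, C6), and with two equivalents the crowded C2 position stays free.

Step 3
Reactants: 5 4,6-diiodobenzene-1,3-diol; 3 4-(chloromethyl)-1,2-dimethoxybenzene (2.3 equiv)
Product: 6 1,5-diiodo-2,4-bis[(3,4-dimethoxybenzyl)oxy]benzene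
Conditions: K2CO3 (3 equiv), n-Bu4NI (5 mol %), DMF, 50 °C
Reagents that add atoms: none
Why: Williamson ether synthesis: both phenoxides are O-benzylated by the activated benzylic chloride (C-alkylation is blocked at the iodinated carbons); one ether later supplies C2 and its aryl ring, the other is a 3,4-dimethoxybenzyl protecting group for O6.

Step 4
Reactants: 7 1,3-dimethoxybenzene
Product: 8 2-(3,5-dimethoxyphenyl)-4,4,5,5-tetramethyl-1,3,2-dioxaborolane
Conditions: B2pin2 (1.0 equiv), [Ir(cod)(OMe)]2 (1 mol %), 4,4'-di-tert-butyl-2,2'-bipyridine (2 mol %), THF, 80 °C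
Reagents that add atoms: bis(pinacolato)diboron, CC1(C)OB(OC1(C)C)B1OC(C)(C)C(C)(C)O1
Why: Iridium-catalysed aromatic C–H borylation is sterically controlled and functionalises the only C–H bond of a 1,3-disubstituted arene that has no ortho substituent, C5.

Step 5
Reactants: 8 2-(3,5-dimethoxyphenyl)-4,4,5,5-tetramethyl-1,3,2-dioxaborolane; 9 bromoethene (vinyl bromide, 1 M in THF, 2 equiv)
Product: 10 1-ethenyl-3,5-dimethoxybenzene (3,5-dimethoxystyrene)
Conditions: Pd(PPh3)4 (3 mol %), K2CO3 (3 equiv), THF/H2O (4:1), 65 °C, sealed tube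
Reagents that add atoms: none
Why: Suzuki–Miyaura coupling of the arylboronate with a vinyl halide gives the styrene directly.

Step 6
Reactants: 6 1,5-diiodo-2,4-bis[(3,4-dimethoxybenzyl)oxy]benzene (3 equiv); 11 carbon monoxide; 8 2-(3,5-dimethoxyphenyl)-4,4,5,5-tetramethyl-1,3,2-dioxaborolane (1 equiv)
Product: 12 {2,4-bis[(3,4-dimethoxybenzyl)oxy]-5-iodophenyl}(3,5-dimethoxyphenyl)methanone
Conditions: CO (1 atm), PdCl2(PPh3)2 (3 mol %), K2CO3 (3 equiv), anisole/H2O (20:1), 80 °C; excess 6 recovered by chromatography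
Reagents that add atoms: none
Why: Carbonylative Suzuki–Miyaura coupling: oxidative addition into one C–I bond, CO insertion (favoured over direct transmetalation for an ortho-alkoxy aryl iodide under CO), transmetalation and reductive elimination give the diaryl ketone, and the threefold excess of symmetrical 6 holds the reaction at mono-acylation.

Step 7
Reactants: 12 {2,4-bis[(3,4-dimethoxybenzyl)oxy]-5-iodophenyl}(3,5-dimethoxyphenyl)methanone
Product: 13 N'-[{2,4-bis[(3,4-dimethoxybenzyl)oxy]-5-iodophenyl}(3,5-dimethoxyphenyl)methylidene]-4-methylbenzenesulfonohydrazide (E/Z mixture)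
Conditions: TsNHNH2 (1.5 equiv), PPTS (10 mol %), EtOH, 80 °C
Reagents that add atoms: 4-methylbenzenesulfonohydrazide, Cc1ccc(cc1)S(=O)(=O)NN
Why: Acid-catalysed condensation gives the N-tosylhydrazone (Bamford–Stevens diazo precursor); the E/Z ratio is irrelevant because both isomers give the same diazo compound.

Step 8
Reactants: 13 N'-[{2,4-bis[(3,4-dimethoxybenzyl)oxy]-5-iodophenyl}(3,5-dimethoxyphenyl)methylidene]-4-methylbenzenesulfonohydrazide
Product: 15 (2S,3S)-6-[(3,4-dimethoxybenzyl)oxy]-2-(3,4-dimethoxyphenyl)-3-(3,5-dimethoxyphenyl)-5-iodo-2,3-dihydro-1-benzofuran (trans), via diaryldiazomethane 14 (not isolated)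
Conditions: [Co(3,5-DitBu-ChenPhyrin)] (5 mol %; cobalt complex of the dianion of 5,15-bis(3,5-di-tert-butylphenyl)-10,20-bis[2,6-bis(2,2-dimethylcyclopropanecarboxamido)phenyl]porphyrin; the ligand enantiomer is chosen by trial to deliver (2S,3S)-15), Cs2CO3 (2 equiv), 1,4-dioxane, 0.05 M, 60–70 °C, Ar
Reagents that add atoms: none
Why: Proposed new method: base converts 13 into diazo compound 14, which the divalent-cobalt porphyrin turns (loss of N2) into a cobalt-bound diarylmethyl radical; 1,5-hydrogen-atom transfer from the ortho ArCH2O group gives an α-aryloxybenzyl radical that closes the five-membered ring by homolytic substitution at the Co–C bond (C2–C3 bond), the chiral amide-lined cavity selecting the enantiotopic face at C3 and the stepwise closure placing the two aryl groups trans (also the thermodynamic isomer), while the non-electrophilic radical carbene avoids oxonium-ylide pathways; the closest known reactions are cobalt-metalloradical enantioselective intramolecular C–H alkylation with aryldiazomethanes from aldehyde sulfonylhydrazones (giving 2-aryl-2,3-dihydrobenzofurans) and dirhodium donor/donor-carbene C–H insertion (giving 2,3-diaryl-2,3-dihydrobenzofurans).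

Step 9
Reactants: 15 (2S,3S)-6-[(3,4-dimethoxybenzyl)oxy]-2-(3,4-dimethoxyphenyl)-3-(3,5-dimethoxyphenyl)-5-iodo-2,3-dihydro-1-benzofuran; 10 1-ethenyl-3,5-dimethoxybenzene (1.5 equiv)
Product: 16 (2S,3S)-6-[(3,4-dimethoxybenzyl)oxy]-2-(3,4-dimethoxyphenyl)-3-(3,5-dimethoxyphenyl)-5-[(E)-2-(3,5-dimethoxyphenyl)ethenyl]-2,3-dihydro-1-benzofuran
Conditions: Pd(OAc)2 (5 mol %), n-Bu4NCl (1 equiv), K2CO3 (2.5 equiv), DMF, 80 °C
Reagents that add atoms: none
Why: Mizoroki–Heck reaction (Jeffery conditions): syn-carbopalladation of the styrene and syn-β-hydride elimination give the E-stilbene, and the benzylic stereocentres are not touched by carbonate at 80 °C.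

Step 10
Reactants: 16 (2S,3S)-6-[(3,4-dimethoxybenzyl)oxy]-2-(3,4-dimethoxyphenyl)-3-(3,5-dimethoxyphenyl)-5-[(E)-2-(3,5-dimethoxyphenyl)ethenyl]-2,3-dihydro-1-benzofuran
Product: 17 (2S,3S)-2-(3,4-dihydroxyphenyl)-3-(3,5-dihydroxyphenyl)-5-[(E)-2-(3,5-dihydroxyphenyl)ethenyl]-2,3-dihydro-1-benzofuran-6-ol (CNP0263230.1)
Conditions: BBr3 (14 equiv), C6HMe5 (3 equiv), CH2Cl2, −78 → 0 °C, dark; MeOH then aq. NaHCO3
Reagents that add atoms: none
Why: Lewis-acid ether cleavage: BBr3 removes the 3,4-dimethoxybenzyl group at low temperature (cation trapped by pentamethylbenzene) and then the six methyl ethers by bromide attack at the O-methyl carbons; C3 is not involved, any reversible C2–O ionisation re-closes to the favoured trans isomer, and the E-alkene is retained.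

**Compound list**

1 | 1,2-dimethoxybenzene | COc1ccccc1OC | starting material
2 | formaldehyde (paraformaldehyde) | C=O | starting material
3 | 4-(chloromethyl)-1,2-dimethoxybenzene | COc1ccc(CCl)cc1OC | intermediate
4 | benzene-1,3-diol | Oc1cccc(O)c1 | starting material
5 | 4,6-diiodobenzene-1,3-diol | Oc1cc(O)c(I)cc1I | intermediate
6 | 1,5-diiodo-2,4-bis[(3,4-dimethoxybenzyl)oxy]benzene | COc1ccc(COc2cc(OCc3ccc(OC)c(OC)c3)c(I)cc2I)cc1OC | intermediate
7 | 1,3-dimethoxybenzene | COc1cccc(OC)c1 | starting material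
8 | 2-(3,5-dimethoxyphenyl)-4,4,5,5-tetramethyl-1,3,2-dioxaborolane | COc1cc(OC)cc(c1)B1OC(C)(C)C(C)(C)O1 | intermediate
9 | bromoethene | BrC=C | starting material
10 | 1-ethenyl-3,5-dimethoxybenzene | C=Cc1cc(OC)cc(OC)c1 | intermediate
11 | carbon monoxide | [C-]#[O+] | starting material
12 | {2,4-bis[(3,4-dimethoxybenzyl)oxy]-5-iodophenyl}(3,5-dimethoxyphenyl)methanone | COc1cc(OC)cc(c1)C(=O)c1cc(I)c(OCc2ccc(OC)c(OC)c2)cc1OCc1ccc(OC)c(OC)c1 | intermediate
13 | N'-[{2,4-bis[(3,4-dimethoxybenzyl)oxy]-5-iodophenyl}(3,5-dimethoxyphenyl)methylidene]-4-methylbenzenesulfonohydrazide (E/Z mixture) | Cc1ccc(cc1)S(=O)(=O)NN=C(c1cc(OC)cc(OC)c1)c1cc(I)c(OCc2ccc(OC)c(OC)c2)cc1OCc1ccc(OC)c(OC)c1 | intermediate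
14 | 1-[diazo(3,5-dimethoxyphenyl)methyl]-2,4-bis[(3,4-dimethoxybenzyl)oxy]-5-iodobenzene | [N-]=[N+]=C(c1cc(OC)cc(OC)c1)c1cc(I)c(OCc2ccc(OC)c(OC)c2)cc1OCc1ccc(OC)c(OC)c1 | intermediate (not isolated)
15 | (2S,3S)-6-[(3,4-dimethoxybenzyl)oxy]-2-(3,4-dimethoxyphenyl)-3-(3,5-dimethoxyphenyl)-5-iodo-2,3-dihydro-1-benzofuran | Ic1cc2c(cc1OCc1ccc(OC)c(OC)c1)O[C@H](c1ccc(OC)c(OC)c1)[C@H]2c1cc(OC)cc(OC)c1 | intermediate
16 | (2S,3S)-6-[(3,4-dimethoxybenzyl)oxy]-2-(3,4-dimethoxyphenyl)-3-(3,5-dimethoxyphenyl)-5-[(E)-2-(3,5-dimethoxyphenyl)ethenyl]-2,3-dihydro-1-benzofuran | COc1cc(OC)cc(/C=C/c2cc3c(cc2OCc2ccc(OC)c(OC)c2)O[C@H](c2ccc(OC)c(OC)c2)[C@H]3c2cc(OC)cc(OC)c2)c1 | intermediate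
17 | (2S,3S)-2-(3,4-dihydroxyphenyl)-3-(3,5-dihydroxyphenyl)-5-[(E)-2-(3,5-dihydroxyphenyl)ethenyl]-2,3-dihydro-1-benzofuran-6-ol | Oc1cc(O)cc(/C=C/c2cc3c(cc2O)O[C@H](c2ccc(O)c(O)c2)[C@H]3c2cc(O)cc(O)c2)c1 | target

**Step count**

Total steps: 10. Longest linear sequence: 7 steps (steps 1, 3, 6, 7, 8, 9, 10; the branch from resorcinol through steps 2, 3, 6–10 is equally long).

**Steps most likely to fail, with fallbacks**

Step 8 (cobalt metalloradical ring closure). The diaryl diazo compound is more hindered and gives a more stabilised carbene radical than the aldehyde-derived cases that are known, so conversion and ee at C3 are uncertain. Only C3 has to be controlled by the catalyst, because C2 can be corrected by acid-mediated epimerisation. Fallback: set out from ketone 12 and condense it with hydrazine hydrate (EtOH, cat. AcOH, 80 °C) to the free hydrazone {2,4-bis[(3,4-dimethoxybenzyl)oxy]-5-iodophenyl}(3,5-dimethoxyphenyl)methanone hydrazone F1. Oxidise F1 with activated MnO2 (CH2Cl2, 0 °C) to a filtered solution of diazo compound 14. Add this to Rh2(S-PTAD)4 (dirhodium tetrakis[(S)-(1-adamantyl)(phthalimido)acetate], 1 mol %, CH2Cl2, −20 °C; the R antipode if the other series results). This two-electron donor/donor carbene C–H insertion gives mainly the cis isomer (2R,3S)-6-[(3,4-dimethoxybenzyl)oxy]-2-(3,4-dimethoxyphenyl)-3-(3,5-dimethoxyphenyl)-5-iodo-2,3-dihydro-1-benzofuran F2. Catalytic BF3·OEt2 (CH2Cl2, −40 °C) then epimerises C2 through reversible C2–O ionisation to the trans compound 15, where the route is rejoined.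

Step 6 (mono-selective carbonylative coupling of a symmetrical diiodide). Over-acylation, direct biaryl coupling or sluggish transmetalation of the pinacol boronate may erode the yield. Fallback: set out from 6 and exchange one iodine only with i-PrMgCl·LiCl (1.05 equiv, THF, −40 °C); the aryl-magnesium species formed resists a second exchange. Quenching with DMF gives 2,4-bis[(3,4-dimethoxybenzyl)oxy]-5-iodobenzaldehyde F3. Rhodium-catalysed 1,2-addition of boronate 8 ([Rh(cod)(OH)]2 2 mol %, dioxane/H2O, 60 °C) gives the racemic carbinol {2,4-bis[(3,4-dimethoxybenzyl)oxy]-5-iodophenyl}(3,5-dimethoxyphenyl)methanol F4. Oxidation with MnO2 (CH2Cl2, rt) returns to ketone 12.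

Step 10 (global deprotection next to an acid-sensitive 2,4-dioxygenated stilbene). Fallback: move the Lewis-acid step ahead of stilbene formation and finish with a mild deacetylation. Set out from 15 and treat it with BBr3/C6HMe5 (CH2Cl2, −78 → 0 °C; no alkene present) to obtain (2S,3S)-2-(3,4-dihydroxyphenyl)-3-(3,5-dihydroxyphenyl)-5-iodo-2,3-dihydro-1-benzofuran-6-ol F5. Peracetylate (Ac2O, pyridine, cat. DMAP) to its pentaacetate F6. In parallel, demethylate styrene 10 (BBr3, CH2Cl2, −78 → 0 °C) to 5-ethenylbenzene-1,3-diol F7 and acetylate the crude at once (Ac2O, pyridine) to 5-ethenyl-1,3-phenylene diacetate F8. Heck coupling of F6 with F8 (Pd(OAc)2, P(o-tol)3, Et3N, DMF, 90 °C) gives the heptaacetate of the target F9. Degassed K2CO3/MeOH at 0 °C followed by acidification returns to the route at 17.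

**Further compounds**

F1 | step 8 | {2,4-bis[(3,4-dimethoxybenzyl)oxy]-5-iodophenyl}(3,5-dimethoxyphenyl)methanone hydrazone | NN=C(c1cc(OC)cc(OC)c1)c1cc(I)c(OCc2ccc(OC)c(OC)c2)cc1OCc1ccc(OC)c(OC)c1
F2 | step 8 | (2R,3S)-6-[(3,4-dimethoxybenzyl)oxy]-2-(3,4-dimethoxyphenyl)-3-(3,5-dimethoxyphenyl)-5-iodo-2,3-dihydro-1-benzofuran (cis) | Ic1cc2c(cc1OCc1ccc(OC)c(OC)c1)O[C@@H](c1ccc(OC)c(OC)c1)[C@H]2c1cc(OC)cc(OC)c1
F3 | step 6 | 2,4-bis[(3,4-dimethoxybenzyl)oxy]-5-iodobenzaldehyde | O=Cc1cc(I)c(OCc2ccc(OC)c(OC)c2)cc1OCc1ccc(OC)c(OC)c1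
F4 | step 6 | {2,4-bis[(3,4-dimethoxybenzyl)oxy]-5-iodophenyl}(3,5-dimethoxyphenyl)methanol (racemic) | OC(c1cc(OC)cc(OC)c1)c1cc(I)c(OCc2ccc(OC)c(OC)c2)cc1OCc1ccc(OC)c(OC)c1
F5 | step 10 | (2S,3S)-2-(3,4-dihydroxyphenyl)-3-(3,5-dihydroxyphenyl)-5-iodo-2,3-dihydro-1-benzofuran-6-ol | Ic1cc2c(cc1O)O[C@H](c1ccc(O)c(O)c1)[C@H]2c1cc(O)cc(O)c1
F6 | step 10 | pentaacetate of F5 | Ic1cc2c(cc1OC(C)=O)O[C@H](c1ccc(OC(C)=O)c(OC(C)=O)c1)[C@H]2c1cc(OC(C)=O)cc(OC(C)=O)c1
F7 | step 10 | 5-ethenylbenzene-1,3-diol | C=Cc1cc(O)cc(O)c1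
F8 | step 10 | 5-ethenyl-1,3-phenylene diacetate | C=Cc1cc(OC(C)=O)cc(OC(C)=O)c1
F9 | step 10 | heptaacetate of 17 | CC(=O)Oc1cc(OC(C)=O)cc(/C=C/c2cc3c(cc2OC(C)=O)O[C@H](c2ccc(OC(C)=O)c(OC(C)=O)c2)[C@H]3c2cc(OC(C)=O)cc(OC(C)=O)c2)c1
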